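# Total synthesis of the target (14)

**Retrosynthetic overview**
1. 14 comes from the p-hydroxybenzoate of the secondary alcohol in epoxy-diol 11. Diol 11 comes from hydroxyl-directed epoxidation of the ring-B alkene in diol 10.
2. The secondary carbinol in 10 is set by hydroxyl-directed reduction of β-hydroxy ketone 9. Ketone 9 is the oxidised form of bicyclic diol 8.
3. Ring B (the seven-membered ring) is closed last, by RCM of diene 7. Diene 7 carries the tertiary isopropyl carbinol, made by adding iPr-Ce to the ring-A ketone of 6.
4. Ring A (the cyclopentanone) is formed first. Catalytic asymmetric conjugate allylation of 3-methylcyclopentenone sets the quaternary C–Me centre and gives a regiodefined enol silane. Aldol of that enolate with 3-methylbut-3-enal installs the ring-B side chain.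

**Assumption:** 4-acetoxybenzoyl chloride is commercially available. The side-chain carbinol epimers from the aldol (step 3) are carried forward together, because that centre is oxidised at step 6 and reset at step 7.

---

## Route

**Step 1**
Reactants: 1 (3-methylcyclopent-2-en-1-one, CC1=CC(=O)CC1); 2 (allyltrimethylsilane, C=CC[Si](C)(C)C)
Product: 3 (trimethyl{[(3R)-3-methyl-3-(prop-2-en-1-yl)cyclopent-1-en-1-yl]oxy}silane, C=CC[C@@]1(C)CCC(O[Si](C)(C)C)=C1)
Conditions: chiral IDPi Brønsted acid (2–5 mol %), pentane/CH2Cl2, –40 °C, 48 h; catalyst enantiomer chosen to give (R)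
Reagents that add atoms: none (allyl and TMS both come from 2)
Why: Proposed new method: the IDPi is silylated in situ by 2 (propene lost), giving a chiral silylium–IDPi ion pair that binds the enone. Allyl transfer to the β-carbon (β-silyl cation) and return of TMS⁺ to the enolate oxygen regenerate the catalyst. This creates the all-carbon quaternary C3 and a regiodefined C1=C2 enol silane; the closest known reactions are TiCl4-promoted Hosomi–Sakurai conjugate allylation of β,β-disubstituted enones (racemic) and IDPi-catalysed Mukaiyama-type additions, but catalytic enantioselective conjugate allylation of a β,β-disubstituted cyclic enone has not been shown.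

**Step 2**
Reactants: 4 (3-methylbut-3-en-1-ol, CC(=C)CCO)
Product: 5 (3-methylbut-3-enal, CC(=C)CC=O)
Conditions: Dess–Martin periodinane, NaHCO3, CH2Cl2, 0 °C, 1 h; filtered and used immediately as a solution
Reagents that add atoms: none
Why: Dess–Martin oxidation of a primary alcohol under buffered conditions keeps the β,γ-alkene from isomerising to prenal.

**Step 3**
Reactants: 3; 5
Product: 6 (3-allyl-3-methyl-2-[3-methyl-1-(trimethylsilyloxy)but-3-en-1-yl]cyclopentan-1-one, C=CC[C@@]1(C)CCC(=O)[C@@H]1C(O[Si](C)(C)C)CC(C)=C; side-chain carbinol epimeric)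
Conditions: (a) MeLi (0.95 equiv), THF, 0 °C, 30 min; (b) 5, –78 °C, 1 h; (c) Me3SiCl, –78 °C → rt
Reagents that add atoms: chlorotrimethylsilane, C[Si](C)(C)Cl
Why: House-type MeLi cleavage of the enol silane gives the lithium enolate only at C2, next to the quaternary centre, and aldol (Zimmerman–Traxler) with 5 forms the C–C bond. The aldehyde approaches anti to the slightly larger allyl group, so the side chain ends up cis to Me (trans ring-B tethers). The lithium aldolate is trapped as the TMS ether to prevent retro-aldol and to stop chelation in step 4.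

**Step 4**
Reactants: 6
Product: 7 (diol, C=CC[C@@]1(C)CC[C@@](O)(C(C)C)[C@@H]1C(O)CC(C)=C; carbinol epimeric)
Conditions: anhydrous CeCl3, iPrLi, THF, –78 °C, 2 h; then PPTS, MeOH, rt
Reagents that add atoms: isopropyllithium, CC(C)[Li]
Why: Organocerium addition to the hindered ketone suppresses enolisation and β-hydride reduction. The non-chelating OTMS arm makes the iPr group add anti to the neighbouring side chain, so the new tertiary OH is cis to it; PPTS then removes TMS.

**Step 5**
Reactants: 7
Product: 8 (bicyclic diol with trisubstituted cycloheptene, CC(C)[C@]1(O)CC[C@]2(C)CC=C(C)CC(O)[C@H]21; carbinol epimeric)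
Conditions: Hoveyda–Grubbs II (10 mol %), 1,4-benzoquinone (20 mol %), toluene (0.004 M), 80 °C, 4 h
Reagents that add atoms: none (ethylene is lost)
Why: Ring-closing metathesis joins the allyl and methallyl arms to give the Z-cycloheptene, forming Ce=Cg(Me) and ring B with the ring fusion set in step 3; free hydroxyls are tolerated.

**Step 6**
Reactants: 8
Product: 9 (β-hydroxy ketone, CC(C)[C@]1(O)CC[C@]2(C)CC=C(C)CC(=O)[C@H]21)
Conditions: Dess–Martin periodinane (1.5 equiv), NaHCO3 (5 equiv), CH2Cl2, 0 °C, 30 min
Reagents that add atoms: none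
Why: Chemoselective oxidation of the secondary alcohol (the tertiary alcohol and alkene are untouched) converges the two carbinol epimers into one ketone.

**Step 7**
Reactants: 9
Product: 10 (diol, CC(C)[C@]1(O)CC[C@]2(C)CC=C(C)C[C@H](O)[C@H]21)
Conditions: Me4NBH(OAc)3 (5 equiv), MeCN/AcOH 1:1, –20 → 0 °C, 12 h
Reagents that add atoms: none (hydride adds H only)
Why: Evans–Saksena directed reduction: the tertiary alkoxy-borohydride on C-a delivers hydride to the ketone from the face on which the ring-A carbon sits. This sets the C–O configuration (O on the face opposite the ring-A carbon, cis to the ring-fusion H).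

**Step 8**
Reactants: 10
Product: 11 (epoxy diol, CC(C)[C@]1(O)CC[C@]2(C)C[C@@H]3O[C@]3(C)C[C@H](O)[C@H]21)
Conditions: mCPBA (1.05 equiv), NaHCO3, CH2Cl2, –20 °C, 2 h
Reagents that add atoms: mCPBA, O=C(OO)c1cccc(Cl)c1
Why: Henbest-type hydroxyl-directed epoxidation of the homoallylic secondary alcohol delivers the epoxide oxygen syn to that OH, which is the configuration required in the target.

**Step 9**
Reactants: 11; 12 (4-acetoxybenzoyl chloride, CC(=O)Oc1ccc(cc1)C(Cl)=O)
Product: 13 (epoxy alcohol 4-acetoxybenzoate, CC(C)[C@]1(O)CC[C@]2(C)C[C@@H]3O[C@]3(C)C[C@H](OC(=O)c3ccc(OC(C)=O)cc3)[C@H]21)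
Conditions: 12 (2 equiv), pyridine (5 equiv), DMAP (0.2 equiv), CH2Cl2, 0 °C → rt, 6 h
Reagents that add atoms: none beyond reactant 12
Why: Nucleophilic acylation occurs only at the secondary alcohol without touching the hindered tertiary alcohol, and pyridine buffers HCl to protect the epoxide; configuration is retained.

**Step 10**
Reactants: 13
Product: 14 (target, CC(C)[C@]1(O)CC[C@]2(C)C[C@@H]3O[C@]3(C)C[C@H](OC(=O)c3ccc(O)cc3)[C@H]21)
Conditions: K2CO3 (1 equiv), MeOH, 0 °C, 15 min
Reagents that add atoms: none
Why: The aryl acetate is far more labile to methanolysis than the secondary p-hydroxybenzoate, and the epoxide and tertiary alcohol survive.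

---

## Compound list

| # | Name | SMILES | Role |
|---|---|---|---|
| 1 | 3-methylcyclopent-2-en-1-one | CC1=CC(=O)CC1 | starting material |
| 2 | allyltrimethylsilane | C=CC[Si](C)(C)C | starting material |
| 3 | (3R)-3-allyl-3-methylcyclopent-1-enyl TMS ether | C=CC[C@@]1(C)CCC(O[Si](C)(C)C)=C1 | intermediate |
| 4 | 3-methylbut-3-en-1-ol | CC(=C)CCO | starting material |
| 5 | 3-methylbut-3-enal | CC(=C)CC=O | intermediate |
| 6 | aldol TMS ether (carbinol epimeric) | C=CC[C@@]1(C)CCC(=O)[C@@H]1C(O[Si](C)(C)C)CC(C)=C | intermediate |
| 7 | acyclic diene diol (carbinol epimeric) | C=CC[C@@]1(C)CC[C@@](O)(C(C)C)[C@@H]1C(O)CC(C)=C | intermediate |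
| 8 | bicyclic cycloheptene diol (carbinol epimeric) | CC(C)[C@]1(O)CC[C@]2(C)CC=C(C)CC(O)[C@H]21 | intermediate |
| 9 | bicyclic β-hydroxy ketone | CC(C)[C@]1(O)CC[C@]2(C)CC=C(C)CC(=O)[C@H]21 | intermediate |
| 10 | bicyclic diol (correct carbinol) | CC(C)[C@]1(O)CC[C@]2(C)CC=C(C)C[C@H](O)[C@H]21 | intermediate |
| 11 | epoxy diol | CC(C)[C@]1(O)CC[C@]2(C)C[C@@H]3O[C@]3(C)C[C@H](O)[C@H]21 | intermediate |
| 12 | 4-acetoxybenzoyl chloride | CC(=O)Oc1ccc(cc1)C(Cl)=O | starting material |
| 13 | epoxy alcohol 4-acetoxybenzoate | CC(C)[C@]1(O)CC[C@]2(C)C[C@@H]3O[C@]3(C)C[C@H](OC(=O)c3ccc(OC(C)=O)cc3)[C@H]21 | intermediate |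
| 14 | target | CC(C)[C@]1(O)CC[C@]2(C)C[C@@H]3O[C@]3(C)C[C@H](OC(=O)c3ccc(O)cc3)[C@H]21 | target |

---

**Total steps:** 10 (including the aldehyde preparation).
**Longest linear sequence:** 9 steps (1 → 3 → 6 → 7 → 8 → 9 → 10 → 11 → 13 → 14).

**Three steps most likely to fail**
1. **Step 1 (the proposed new step).** The catalyst must discriminate the two enone faces and deliver the allyl to a hindered β,β-disubstituted carbon in good ee, without competing 1,2-allylation.
   - Fallback (known chemistry): Cu/Josiphos-catalysed asymmetric conjugate addition of MeMgBr to 3-allylcyclopent-2-enone (from 3-ethoxycyclopentenone plus allylMgBr, then acid). Trap the magnesium enolate with TMSCl to give 3.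
2. **Step 4.** A secondary-alkyl nucleophile adding to a ketone flanked by a tertiary centre and a β-quaternary centre risks enolisation, reduction or poor diastereoselectivity.
   - Fallback: run RCM first, then add isopropenyl-CeCl2 (an sp² nucleophile with no β-hydride) to the bicyclic ketone. Then do a hydroxyl-directed Crabtree hydrogenation of the isopropenyl group.
3. **Step 8.** The substrate-directed face selectivity of epoxidation on a flexible seven-membered ring may be modest.
   - Fallback: catalyst-controlled Shi epoxidation (fructose-derived ketone, Oxone), using whichever catalyst enantiomer matches, in place of substrate direction.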